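**Plan**

Retrosynthesis: the O–CH3 bond and the aryl O–S bond of the target are traced back to one intermediate, a cyclic diaryl sulfate in which a single SO2 unit bridges both phenol oxygens. Its two S–O bonds are cut to a symmetric N-protected bisphenol and SO2F2. The imidazole is cut at its four C–N bonds (formamide supplies N1, C2 and N3) and at C4–C5 (acyloin coupling of two 4-methoxyphenylacetate units).
Forward: the C4–C5 bond comes first, then the imidazole ring, N-SEM protection (SEM = 2-(trimethylsilyl)ethoxymethyl) and release of both phenols. A 15-membered [4.3]paracyclophane ring is then closed at sulfur. In the last step, in one flask, it is opened by one hydrolytic S–O cleavage, the freed phenoxide is methylated and SEM is removed, so the two regioisomeric N-SEM series are never isolated and converge on one compound.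
Enabling feature: the two para oxygen atoms sit on benzyl arms fixed cis on the C4=C5 edge of the imidazole ring and differ in the target only as OCH3 against OSO3H. A three-atom O–S–O bridge can therefore span them, and because N–H tautomerism makes the two arms equivalent it does not matter which S–O bond of the ring is cleaved later.
Stereochemistry: the target has no stereocentre and no stereogenic double bond; the only stereocentre on the way (the racemic carbinol carbon of the acyloin) disappears when the imidazole forms.

Key step: step 5

Remark: the target is written as the neutral hydrogen sulfate; it is expected to exist, and to be isolated, as the imidazolium–sulfate inner salt, which is the same compound.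

Naming used below: "C5 arm" is the benzyl group on the ring carbon next to the SEM-bearing N1, and "C4 arm" is the benzyl group on the ring carbon next to N3.

Step 1
Reactants: 1 methyl 4-methoxyphenylacetate (two molecules)
Product: 3 3-hydroxy-1,4-bis(4-methoxyphenyl)butan-2-one (racemic acyloin), via bis(trimethylsilyl) enediol ether 2 (not isolated)
Conditions: Na (dispersion, 4.2 equiv), Me3SiCl (4.5 equiv), toluene, reflux; filter, concentrate; then 1 M HCl, THF, rt, under N2
Reagents that add atoms: chlorotrimethylsilane, C[Si](C)(C)Cl (silyl groups of intermediate 2 only)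
Why: Rühlmann variant of the acyloin condensation: sodium reduces the ester to ketyl radical anions that couple at carbon, Me3SiCl traps the enediolate and the methoxide so that Claisen condensation of the acidic arylacetate is suppressed, and mild acid then releases the racemic α-hydroxy ketone, whose single stereocentre is erased in step 2.

Step 2
Reactants: 3 3-hydroxy-1,4-bis(4-methoxyphenyl)butan-2-one; 4 formamide
Product: 5 4,5-bis(4-methoxybenzyl)-1H-imidazole
Conditions: HCONH2 (neat, large excess), 180 °C, N2
Reagents that add atoms: formamide, NC=O (compound 4)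
Why: Bredereck imidazole synthesis: hot formamide delivers both nitrogen atoms and the C2 carbon, and the α-hydroxy ketone condenses, cyclises and dehydrates to the 4,5-disubstituted imidazole, as is known for benzoin and for aliphatic acyloins.

Step 3
Reactants: 5 4,5-bis(4-methoxybenzyl)-1H-imidazole; 6 2-(trimethylsilyl)ethoxymethyl chloride (SEM chloride)
Product: 7 4,5-bis(4-methoxybenzyl)-1-SEM-imidazole
Conditions: NaH (1.2 equiv), THF, 0 °C; SEMCl (1.1 equiv), 0 °C to rt
Reagents that add atoms: SEM chloride, C[Si](C)(C)CCOCCl (compound 6)
Why: N-alkylation of the sodium imidazolide by the reactive chloromethyl ether; the two ring nitrogens are equivalent in the symmetric 4,5-disubstituted imidazole, so a single N-SEM compound should result.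

Step 4
Reactants: 7 4,5-bis(4-methoxybenzyl)-1-SEM-imidazole
Product: 8 4,5-bis(4-hydroxybenzyl)-1-SEM-imidazole (bisphenol)
Conditions: NaSEt (6 equiv), DMF, 120 °C; then 1 M HCl to pH 8
Reagents that add atoms: none
Why: SN2 O-demethylation of aryl methyl ethers by ethanethiolate in a dipolar aprotic solvent; the two anisole rings are insulated from each other by CH2 groups so both react, and the base-stable N-SEM aminal is not exposed to any acid.

Step 5
Reactants: 8 4,5-bis(4-hydroxybenzyl)-1-SEM-imidazole; 9 sulfuryl fluoride
Product: 12 cyclic diaryl sulfate of 8 (15-membered [4.3]paracyclophane; both phenol oxygens bonded to one SO2), via C5-arm fluorosulfate 10 (not isolated), via C4-arm fluorosulfate 11 (not isolated)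
Conditions: DBU (4 equiv), MeCN (2 mM in 8), 60 °C; SO2F2 (1.0 equiv, standardised MeCN solution) added below the surface by syringe pump over 24 h, then 12 h at 60 °C
Reagents that add atoms: sulfuryl fluoride, O=S(=O)(F)F (compound 9)
Why: Proposed new method: the DBU-paired phenoxide of 8 attacks SO2F2 at sulfur and expels fluoride to give fluorosulfate 10 or 11, whose hexavalent sulfur is then attacked by the phenoxide of the neighbouring arm with loss of the second fluoride, so that both O–S bonds arise at one sulfur atom in one flask. The closest known reaction type is sulfur–fluoride exchange of aryl fluorosulfates with phenols or aryl silyl ethers under DBU, which also accounts for the diaryl sulfate by-products seen when a phenol is fluorosulfated under strongly basic conditions short of SO2F2, combined with high-dilution closure of heteroatom-bridged [3.3]paracyclophanes. The single new ring, the 15-membered [4.3]paracyclophane, closes by end-to-end substitution at sulfur: the three-atom O–S–O bridge joins two para oxygens whose benzyl arms are held cis by the four-atom CH2–C=C–CH2 bridge on the C4=C5 edge of the imidazole. No stereocentre is formed. The selectivity needed is ring closure ahead of a second fluorosulfation and of intermolecular exchange; it should be secured by keeping SO2F2 the limiting species at every moment (slow dosing of exactly one equivalent), by the 2 mM concentration, by a temperature at which closure keeps pace with the feed and by the preorganised arms, while bridges of four and three atoms should keep the strain below that of the known [3.3] systems. N-SEM blocks fluorosulfonylation of the imidazole N–H, and any adduct at the basic N3 is itself a fluorosulfuryl donor toward phenoxide and so should do no harm.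

Step 6
Reactants: 12 cyclic diaryl sulfate
Product: 17 melanocin F (4-[(4-methoxyphenyl)methyl]-5-[(4-sulfooxyphenyl)methyl]-1H-imidazole; either N–H tautomer; isolated as the inner salt), via C5-arm sulfate phenoxide 13 (not isolated), via C4-arm sulfate phenoxide 14 (not isolated), via C5-arm sulfate methyl ether 15 (not isolated), via C4-arm sulfate methyl ether 16 (not isolated)
Conditions: KOH (2.2 equiv, powdered), DMSO (2% H2O), rt to 50 °C; then CH3I (1.1 equiv), rt; then Bu4NF (1 M in THF, 6 equiv), 80 °C; AcOH to pH 6 at 0 °C; C18 chromatography (H2O/MeCN)
Reagents that add atoms: potassium hydroxide, [K+].[OH-]; iodomethane, CI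
Why: Three known operations are run in one flask so that the regioisomeric N-SEM intermediates need not be separated: hydroxide attacks the sulfur of the diaryl sulfate and expels an aryloxide (alkaline hydrolysis of a sulfate diester, which should stop at the hydroxide-repelling monoester anion whichever S–O bond breaks), the potassium phenoxide is O-methylated by CH3I under KOH/DMSO Williamson conditions while N-SEM rules out an imidazolide and the small excess of hydroxide consumes surplus CH3I before N3 can be quaternised, and fluoride then fragments the SEM group (attack at silicon, loss of ethylene and formaldehyde) without touching the base-stable aryl sulfate, both regioisomers giving one compound because the N–H tautomers interconvert.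

**Compound list**

1 | methyl 4-methoxyphenylacetate | COC(=O)Cc1ccc(OC)cc1 | starting material
2 | 2,3-bis(trimethylsilyloxy)-1,4-bis(4-methoxyphenyl)but-2-ene (E/Z mixture, geometry without consequence) | COc1ccc(CC(O[Si](C)(C)C)=C(O[Si](C)(C)C)Cc2ccc(OC)cc2)cc1 | intermediate (not isolated)
3 | 3-hydroxy-1,4-bis(4-methoxyphenyl)butan-2-one (racemic) | COc1ccc(CC(=O)C(O)Cc2ccc(OC)cc2)cc1 | intermediate
4 | formamide | NC=O | starting material
5 | 4,5-bis(4-methoxybenzyl)-1H-imidazole | COc1ccc(Cc2nc[nH]c2Cc2ccc(OC)cc2)cc1 | intermediate
6 | 2-(trimethylsilyl)ethoxymethyl chloride (SEM chloride) | C[Si](C)(C)CCOCCl | starting material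
7 | 4,5-bis(4-methoxybenzyl)-1-SEM-imidazole | COc1ccc(Cc2ncn(COCC[Si](C)(C)C)c2Cc2ccc(OC)cc2)cc1 | intermediate
8 | 4,5-bis(4-hydroxybenzyl)-1-SEM-imidazole | Oc1ccc(Cc2ncn(COCC[Si](C)(C)C)c2Cc2ccc(O)cc2)cc1 | intermediate
9 | sulfuryl fluoride | O=S(=O)(F)F | starting material
10 | 1-SEM-imidazole with 4-hydroxybenzyl on C4 and 4-(fluorosulfonyloxy)benzyl on C5 | Oc1ccc(Cc2ncn(COCC[Si](C)(C)C)c2Cc2ccc(OS(=O)(=O)F)cc2)cc1 | intermediate (not isolated)
11 | 1-SEM-imidazole with 4-(fluorosulfonyloxy)benzyl on C4 and 4-hydroxybenzyl on C5 | O=S(=O)(F)Oc1ccc(Cc2ncn(COCC[Si](C)(C)C)c2Cc2ccc(O)cc2)cc1 | intermediate (not isolated)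
12 | cyclic diaryl sulfate of 4,5-bis(4-hydroxybenzyl)-1-SEM-imidazole (15-membered [4.3]paracyclophane) | O=S1(=O)Oc2ccc(cc2)Cc2ncn(COCC[Si](C)(C)C)c2Cc2ccc(O1)cc2 | intermediate
13 | dipotassium 4-{[4-(4-oxidobenzyl)-1-SEM-imidazol-5-yl]methyl}phenyl sulfate (sulfate on the C5 arm, phenoxide on the C4 arm) | [O-]c1ccc(Cc2ncn(COCC[Si](C)(C)C)c2Cc2ccc(OS(=O)(=O)[O-])cc2)cc1.[K+].[K+] | intermediate (not isolated)
14 | dipotassium 4-{[5-(4-oxidobenzyl)-1-SEM-imidazol-4-yl]methyl}phenyl sulfate (sulfate on the C4 arm, phenoxide on the C5 arm) | [O-]S(=O)(=O)Oc1ccc(Cc2ncn(COCC[Si](C)(C)C)c2Cc2ccc([O-])cc2)cc1.[K+].[K+] | intermediate (not isolated)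
15 | potassium 4-{[4-(4-methoxybenzyl)-1-SEM-imidazol-5-yl]methyl}phenyl sulfate | COc1ccc(Cc2ncn(COCC[Si](C)(C)C)c2Cc2ccc(OS(=O)(=O)[O-])cc2)cc1.[K+] | intermediate (not isolated)
16 | potassium 4-{[5-(4-methoxybenzyl)-1-SEM-imidazol-4-yl]methyl}phenyl sulfate | [O-]S(=O)(=O)Oc1ccc(Cc2ncn(COCC[Si](C)(C)C)c2Cc2ccc(OC)cc2)cc1.[K+] | intermediate (not isolated)
17 | melanocin F | COc1ccc(Cc2[nH]cnc2Cc2ccc(OS(=O)(=O)O)cc2)cc1 | target

Total step count: 6
Longest linear sequence: 6 steps (1 to 17)

**Steps most likely to fail**

Step 5 (ring closure at sulfur). What may go wrong is that intermolecular exchange to linear and cyclic oligosulfates, or a second fluorosulfation of the same molecule, outruns closure of the strained 15-membered ring. The fallback uses known chemistry only and differentiates the phenols by statistics instead of by a tether. It sets out from bisphenol 8: CH3I (1.0 equiv) and K2CO3 in DMF, followed by chromatography, should give the two monomethyl ethers 1-SEM-4-(4-hydroxybenzyl)-5-(4-methoxybenzyl)imidazole F1 and 1-SEM-5-(4-hydroxybenzyl)-4-(4-methoxybenzyl)imidazole F2, while recovered 8 is recycled directly and the dimethyl ether 7 through step 4. O-Sulfation of the pair with SO3·pyridine in pyridine and work-up with aqueous K2CO3 should give the potassium sulfates, F2 leading to 15 and F1 to 16, where the route is rejoined; only the Bu4NF stage of step 6 then remains.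

Step 6 (ring opening, methylation and removal of SEM in one flask). What may go wrong is quaternisation of N3 while the phenoxide is being capped, slow or incomplete fluoride-induced fragmentation of the aminal in the wet, salt-laden DMSO, retention of an N-hydroxymethyl group, or loss of material when the inner salt is separated from potassium and tetrabutylammonium salts. The fallback removes the N-protecting group before the ring is opened, so that every intermediate is a single compound, no fluoride is needed and acid is used only while the sulfur is still a diester. It sets out from cyclophane 12: 3 M HCl in EtOH/H2O at 70 °C, conditions that aryl sulfate diesters should tolerate, should give the cyclic diaryl sulfate of 4,5-bis(4-hydroxybenzyl)-1H-imidazole F3. KOH in DMSO/H2O, then adjustment to pH 9, opens one S–O bond and should give potassium 4-{[5-(4-hydroxybenzyl)-1H-imidazol-4-yl]methyl}phenyl sulfate F4, one compound because of N–H tautomerism. Me3SiCHN2 with iPr2NEt in MeCN/MeOH at rt then methylates only the phenol, the one group acidic enough to protonate the diazoalkane, and adjustment to pH 6 returns to the target 17.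

Step 4 (double O-demethylation). What may go wrong is attack of the thiolate at the N–CH2–O carbon with loss of the SEM group at the temperature the second demethylation needs. The fallback demethylates before N-protection and masks the phenols in the meantime. It sets out from imidazole 5: BBr3 in CH2Cl2 (−78 °C to rt) should give 4,5-bis(4-hydroxybenzyl)-1H-imidazole F5. TBSCl and imidazole in DMF, with an aqueous work-up that hydrolyses any N-silyl group, give 4,5-bis[4-(tert-butyldimethylsilyloxy)benzyl]-1H-imidazole F6. NaH and SEMCl in THF give its N-SEM derivative 4,5-bis[4-(tert-butyldimethylsilyloxy)benzyl]-1-SEM-imidazole F7. K2CO3 in MeOH at rt cleaves only the two aryl silyl ethers and returns to bisphenol 8.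

**Further compounds**

F1 | step 5 | 1-SEM-4-(4-hydroxybenzyl)-5-(4-methoxybenzyl)imidazole | Oc1ccc(Cc2ncn(COCC[Si](C)(C)C)c2Cc2ccc(OC)cc2)cc1
F2 | step 5 | 1-SEM-5-(4-hydroxybenzyl)-4-(4-methoxybenzyl)imidazole | COc1ccc(Cc2ncn(COCC[Si](C)(C)C)c2Cc2ccc(O)cc2)cc1
F3 | step 6 | cyclic diaryl sulfate of 4,5-bis(4-hydroxybenzyl)-1H-imidazole | O=S1(=O)Oc2ccc(cc2)Cc2nc[nH]c2Cc2ccc(O1)cc2
F4 | step 6 | potassium 4-{[5-(4-hydroxybenzyl)-1H-imidazol-4-yl]methyl}phenyl sulfate | Oc1ccc(Cc2nc[nH]c2Cc2ccc(OS(=O)(=O)[O-])cc2)cc1.[K+]
F5 | step 4 | 4,5-bis(4-hydroxybenzyl)-1H-imidazole | Oc1ccc(Cc2nc[nH]c2Cc2ccc(O)cc2)cc1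
F6 | step 4 | 4,5-bis[4-(tert-butyldimethylsilyloxy)benzyl]-1H-imidazole | CC(C)(C)[Si](C)(C)Oc1ccc(Cc2nc[nH]c2Cc2ccc(O[Si](C)(C)C(C)(C)C)cc2)cc1
F7 | step 4 | 4,5-bis[4-(tert-butyldimethylsilyloxy)benzyl]-1-SEM-imidazole | CC(C)(C)[Si](C)(C)Oc1ccc(Cc2ncn(COCC[Si](C)(C)C)c2Cc2ccc(O[Si](C)(C)C(C)(C)C)cc2)cc1
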